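**Plan**

Retrosynthesis: the C9–C11 bond is cut first, back to an ester of a C7 allylic alcohol with farnesylacetic acid (Ireland–Claisen; the extra carboxyl carbon is lost by radical decarboxylation). Ring B is then opened at C5–C6 to a keto-aldehyde, C6 is removed as CO, and C9–C10 is cut back to 2,2,6-trimethylcyclohexanone.
Forward: ring A is bought; C10 becomes quaternary by palladium-catalysed asymmetric 2-methylallylation; hydroformylation adds C6; ring B is closed at C5=C6 by McMurry coupling; the chain is joined at C9 in step 11.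
Enabling feature: the C5 carbonyl of ring A lies between the quaternary carbons C4 and C10. It cannot enolise and resists ionic addition, but it accepts an electron, so ketyl coupling with the C6 aldehyde closes ring B. The new alkene can only be C5=C6, and its only allylic CH2 is C7.
Stereochemistry: C10 comes from the PHOX ligand (step 2). C5 comes from axial protonation in the Li/NH3 reduction (trans ring fusion). C7 comes from the Luche reduction and is passed to C9 by the suprafacial [3,3] shift, which also places C7=C8. Both chain E-alkenes come unchanged from (2E,6E)-farnesyl bromide.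
Helpers: the C7 oxygen (put in at step 5) leaves in step 11, and the carboxyl carbon leaves in step 12.

Key step: step 4

Remark on locants: ring A = C1–C5 and C10, ring B = C5–C10, side chain from C11 (polypodane numbering).
Assumption: the 2-methylallyl enol carbonate is taken to follow the same sense of induction as the allyl series, where the (S)-ligand gives the (S)-ketone, so the (R)-ligand is used here; if the sense were opposite, the (S)-ligand would be used.

Step 1
Reactants: 1 2,2,6-trimethylcyclohexan-1-one (racemic)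
Product: 3 2-methylprop-2-en-1-yl 2,6,6-trimethylcyclohex-1-en-1-yl carbonate, via lithium enolate 2 (not isolated)
Conditions: LiN(SiMe3)2, THF, 0 °C; then 2-methylallyl chloroformate, −78 °C to rt
Reagents that add atoms: 2-methylallyl chloroformate, CC(=C)COC(=O)Cl
Why: O-acylation of a lithium enolate by a chloroformate (enol carbonate formation); C10–H is the only enolisable position because C4 is quaternary, so one tetrasubstituted enolate forms and the stereocentre of racemic 1 is erased.

Step 2
Reactants: 3 2-methylprop-2-en-1-yl 2,6,6-trimethylcyclohex-1-en-1-yl carbonate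
Product: 4 (2R)-2,6,6-trimethyl-2-(2-methylprop-2-en-1-yl)cyclohexan-1-one
Conditions: Pd2(dba)3 (2.5 mol %), (R)-t-Bu-PHOX [(R)-4-tert-butyl-2-(2-diphenylphosphanylphenyl)-4,5-dihydrooxazole, 6 mol %], THF, 25 °C
Reagents that add atoms: none
Why: decarboxylative asymmetric allylic alkylation (enantioselective Tsuji allylation): zerovalent palladium ionises the allyl carbonate, CO2 is lost, and the ligand-bound palladium enolate and 2-methylallyl unit recombine at C10 on one enolate face, which sets the quaternary stereocentre C10.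

Step 3
Reactants: 4 (2R)-2,6,6-trimethyl-2-(2-methylprop-2-en-1-yl)cyclohexan-1-one
Product: 5 3-methyl-4-[(1R)-1,3,3-trimethyl-2-oxocyclohexyl]butanal (both configurations at C8)
Conditions: Rh(acac)(CO)2 (1 mol %), PPh3 (10 mol %), CO/H2 (1:1, 40 bar), toluene, 90 °C
Reagents that add atoms: carbon monoxide, [C-]#[O+]
Why: rhodium-catalysed hydroformylation of a 1,1-disubstituted alkene, which places the formyl carbon (C6) only on the terminal CH2 (C7) because the other alkene carbon would become quaternary; C8 forms as an unselective CH(CH3) centre that becomes trigonal again in step 7.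

Step 4
Reactants: 5 3-methyl-4-[(1R)-1,3,3-trimethyl-2-oxocyclohexyl]butanal
Product: 6 (4aR)-1,1,4a,6-tetramethyl-1,2,3,4,4a,5,6,7-octahydronaphthalene (both configurations at C8)
Conditions: TiCl3(DME)1.5 (8 equiv), Zn(Cu) (20 equiv), DME, reflux; 5 added over 30 h by syringe pump (final 0.005 M)
Reagents that add atoms: none
Why: McMurry coupling: low-valent titanium (from TiCl3 and Zn(Cu)) makes a ketyl at the aldehyde carbon C6 and at the ketone carbon C5, the two couple on titanium to a cyclic pinacolate (this forms the C5–C6 bond and closes ring B), and at reflux both C–O bonds are cleaved to leave the C5=C6 alkene. The closest known reaction type is the intramolecular titanium-induced keto-aldehyde coupling to cycloalkenes. Ring B closes as a six-membered carbocycle by joining the two carbonyl carbons of a 1,6-keto-aldehyde, so both alkene carbons lie in the ring (endocyclic C5=C6). No stereocentre is created: C5 becomes trigonal, the quaternary C10 from step 2 cannot epimerise, and the C8 mixture is carried on. The step needs ring closure to beat intermolecular pinacol coupling of the aldehyde, which slow addition at high dilution should secure; it also needs the ketone to do nothing else, which the substrate secures because C5 lies between the quaternary C4 and C10 and has no α-hydrogen (no enolisation, no aldol, no alkene migration away from C5=C6).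

Step 5
Reactants: 6 (4aR)-1,1,4a,6-tetramethyl-1,2,3,4,4a,5,6,7-octahydronaphthalene
Product: 7 (4aR)-3,4a,8,8-tetramethyl-4,4a,5,6,7,8-hexahydronaphthalen-2(3H)-one (both configurations at C8)
Conditions: Rh2(cap)4 (dirhodium tetracaprolactamate, 1 mol %), t-BuOOH (70% in water, 5 equiv), K2CO3 (0.5 equiv), CH2Cl2, rt
Reagents that add atoms: tert-butyl hydroperoxide, CC(C)(C)OO
Why: radical allylic C–H oxidation of a cyclic alkene to the enone, the reaction type used to turn 5-ene steroids into 7-ketones; C7 is the only allylic carbon that bears hydrogen (C4 and C10 are quaternary), so the carbonyl can only appear at C7.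

Step 6
Reactants: 7 (4aR)-3,4a,8,8-tetramethyl-4,4a,5,6,7,8-hexahydronaphthalen-2(3H)-one
Product: 9 (4aR,8aS)-3,4a,8,8-tetramethyloctahydronaphthalen-2(1H)-one (both configurations at C8), via lithium enolate 8 (not isolated)
Conditions: Li (3 equiv), NH3 (l)/THF, t-BuOH (1 equiv), −78 °C; then solid NH4Cl
Reagents that add atoms: none
Why: dissolving-metal (Birch-type) reduction of an enone: the C5 carbanion is protonated axially on the α face, opposite to the axial C10 methyl, which sets C5 and gives the trans ring fusion, the usual outcome for angular-methyl octalones.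

Step 7
Reactants: 9 (4aR,8aS)-3,4a,8,8-tetramethyloctahydronaphthalen-2(1H)-one
Product: 11 (4aR,8aS)-3,4a,8,8-tetramethyl-4a,5,6,7,8,8a-hexahydronaphthalen-2(1H)-one, via trimethylsilyl enol ether 10 (not isolated)
Conditions: Me3SiCl, NaI, Et3N, MeCN, rt; pentane extraction and evaporation without purification; then Pd(OAc)2 (1.1 equiv), MeCN, rt
Reagents that add atoms: none
Why: Saegusa–Ito oxidation of the thermodynamic silyl enol ether: equilibrating silylation should give the more substituted C7=C8 enol ether (both C8 epimers converge), and divalent palladium then forms the C8 palladium enolate, which loses the ring hydrogen at C9 by syn β-hydride elimination to give the C8=C9 enone.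

Step 8
Reactants: 11 (4aR,8aS)-3,4a,8,8-tetramethyl-4a,5,6,7,8,8a-hexahydronaphthalen-2(1H)-one
Product: 12 (2S,4aR,8aS)-3,4a,8,8-tetramethyl-1,2,4a,5,6,7,8,8a-octahydronaphthalen-2-ol
Conditions: NaBH4, CeCl3·7H2O, MeOH, −78 to 0 °C
Reagents that add atoms: none
Why: Luche 1,2-reduction of the enone: hydride should add to C7 along the axial direction from the α face, which sets C7 with the hydroxyl quasi-equatorial on the β face (cis to the C10 methyl), the sense seen when 5α-1-en-3-one steroids give 3β-alcohols.

Step 9
Reactants: 13 (2E,6E)-1-bromo-3,7,11-trimethyldodeca-2,6,10-triene (farnesyl bromide); 14 acetic acid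
Product: 16 (4E,8E)-5,9,13-trimethyltetradeca-4,8,12-trienoic acid (farnesylacetic acid), via dilithium enediolate 15 (not isolated)
Conditions: LiN(i-Pr)2 (2.2 equiv), THF/HMPA, 0 to 40 °C; then 13, 0 °C to rt; 1 M HCl work-up
Reagents that add atoms: none
Why: C-alkylation of the acetic acid dianion (SN2 at the primary allylic bromide), which adds C11 and the carboxyl carbon to the farnesyl chain without touching the two E double bonds.

Step 10
Reactants: 12 (2S,4aR,8aS)-3,4a,8,8-tetramethyl-1,2,4a,5,6,7,8,8a-octahydronaphthalen-2-ol; 16 (4E,8E)-5,9,13-trimethyltetradeca-4,8,12-trienoic acid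
Product: 17 (2S,4aR,8aS)-3,4a,8,8-tetramethyl-1,2,4a,5,6,7,8,8a-octahydronaphthalen-2-yl (4E,8E)-5,9,13-trimethyltetradeca-4,8,12-trienoate
Conditions: DCC (1.2 equiv), DMAP (0.1 equiv), CH2Cl2, 0 °C to rt
Reagents that add atoms: none
Why: Steglich esterification of the secondary allylic alcohol under neutral conditions; only the O–H bond is broken, so C7 keeps its configuration.

Step 11
Reactants: 17 (2S,4aR,8aS)-3,4a,8,8-tetramethyl-1,2,4a,5,6,7,8,8a-octahydronaphthalen-2-yl (4E,8E)-5,9,13-trimethyltetradeca-4,8,12-trienoate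
Product: 20 (4E,8E)-5,9,13-trimethyl-2-[(1S,4aS,8aS)-2,5,5,8a-tetramethyl-1,4,4a,5,6,7,8,8a-octahydronaphthalen-1-yl]tetradeca-4,8,12-trienoic acid (both configurations at C11), via silyl ketene acetal 18 (not isolated), via trimethylsilyl ester 19 (not isolated)
Conditions: LiN(i-Pr)2 (1.3 equiv), Me3SiCl/Et3N (3 equiv, present during deprotonation), THF, −78 °C; then 65 °C, 4 h; 1 M HCl work-up
Reagents that add atoms: none
Why: Ireland–Claisen rearrangement: the silyl ketene acetal undergoes a [3,3] shift that is suprafacial over C7–C8–C9, so C11 is delivered to C9 on the β face that carried the C7 oxygen (chirality transfer from C7 to C9, as in Claisen rearrangements of cyclic allylic alcohols that place carbon cis to a neighbouring angular methyl), the double bond moves to C7=C8, and the new C11 centre is left unselective because step 12 removes it.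

Step 12
Reactants: 20 (4E,8E)-5,9,13-trimethyl-2-[(1S,4aS,8aS)-2,5,5,8a-tetramethyl-1,4,4a,5,6,7,8,8a-octahydronaphthalen-1-yl]tetradeca-4,8,12-trienoic acid
Product: 22 (4aS,5S,8aS)-1,1,4a,6-tetramethyl-5-[(3E,7E)-4,8,12-trimethyltrideca-3,7,11-trien-1-yl]-1,2,3,4,4a,5,8,8a-octahydronaphthalene (target), via thiohydroxamate ester 21 (not isolated)
Conditions: 2-mercaptopyridine N-oxide (1.2 equiv), DCC (1.2 equiv), DMAP (cat.), CH2Cl2, rt, dark; then t-BuSH (10 equiv), hν (tungsten lamp), rt
Reagents that add atoms: none
Why: Barton reductive decarboxylation: the N-acyloxypyridinethione fragments to CO2 and the secondary C11 radical, which takes a hydrogen atom from the thiol; C9 is not part of the radical and the isolated double bonds should be inert to this chain reaction.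

**Compound list**

1 | 2,2,6-trimethylcyclohexan-1-one (racemic) | CC1CCCC(C)(C)C1=O | starting material
2 | lithium 2,6,6-trimethylcyclohex-1-en-1-olate | [Li+].[O-]C1=C(C)CCCC1(C)C | intermediate
3 | 2-methylprop-2-en-1-yl 2,6,6-trimethylcyclohex-1-en-1-yl carbonate | CC(=C)COC(=O)OC1=C(C)CCCC1(C)C | intermediate
4 | (2R)-2,6,6-trimethyl-2-(2-methylprop-2-en-1-yl)cyclohexan-1-one | CC(=C)C[C@@]1(C)CCCC(C)(C)C1=O | intermediate
5 | 3-methyl-4-[(1R)-1,3,3-trimethyl-2-oxocyclohexyl]butanal (both configurations at the CH(CH3) carbon) | O=CCC(C)C[C@@]1(C)CCCC(C)(C)C1=O | intermediate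
6 | (4aR)-1,1,4a,6-tetramethyl-1,2,3,4,4a,5,6,7-octahydronaphthalene (both configurations at C6 of the name) | CC1CC=C2C(C)(C)CCC[C@]2(C)C1 | intermediate
7 | (4aR)-3,4a,8,8-tetramethyl-4,4a,5,6,7,8-hexahydronaphthalen-2(3H)-one (both configurations at C3 of the name) | CC1C[C@@]2(C)CCCC(C)(C)C2=CC1=O | intermediate
8 | lithium (4aR,8aS)-3,4a,8,8-tetramethyl-3,4,4a,5,6,7,8,8a-octahydronaphthalen-2-olate | [Li+].[O-]C1=C[C@H]2C(C)(C)CCC[C@]2(C)CC1C | intermediate
9 | (4aR,8aS)-3,4a,8,8-tetramethyloctahydronaphthalen-2(1H)-one (trans-fused; both configurations at C3 of the name) | CC1C[C@@]2(C)CCCC(C)(C)[C@@H]2CC1=O | intermediate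
10 | trimethyl{[(4aR,8aS)-3,4a,8,8-tetramethyl-1,4,4a,5,6,7,8,8a-octahydronaphthalen-2-yl]oxy}silane | CC1=C(O[Si](C)(C)C)C[C@H]2C(C)(C)CCC[C@]2(C)C1 | intermediate
11 | (4aR,8aS)-3,4a,8,8-tetramethyl-4a,5,6,7,8,8a-hexahydronaphthalen-2(1H)-one | CC1=C[C@@]2(C)CCCC(C)(C)[C@@H]2CC1=O | intermediate
12 | (2S,4aR,8aS)-3,4a,8,8-tetramethyl-1,2,4a,5,6,7,8,8a-octahydronaphthalen-2-ol (hydroxyl cis to the angular methyl) | CC1=C[C@@]2(C)CCCC(C)(C)[C@@H]2C[C@@H]1O | intermediate
13 | (2E,6E)-1-bromo-3,7,11-trimethyldodeca-2,6,10-triene (farnesyl bromide) | CC(C)=CCC/C(C)=C/CC/C(C)=C/CBr | starting material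
14 | acetic acid | CC(=O)O | starting material
15 | dilithium ethene-1,1-diolate | [Li+].[Li+].C=C([O-])[O-] | intermediate
16 | (4E,8E)-5,9,13-trimethyltetradeca-4,8,12-trienoic acid (farnesylacetic acid) | CC(C)=CCC/C(C)=C/CC/C(C)=C/CCC(=O)O | intermediate
17 | (2S,4aR,8aS)-3,4a,8,8-tetramethyl-1,2,4a,5,6,7,8,8a-octahydronaphthalen-2-yl (4E,8E)-5,9,13-trimethyltetradeca-4,8,12-trienoate | CC(C)=CCC/C(C)=C/CC/C(C)=C/CCC(=O)O[C@H]1C[C@H]2C(C)(C)CCC[C@]2(C)C=C1C | intermediate
18 | O-trimethylsilyl ketene acetal of ester 17 | CC(C)=CCC/C(C)=C/CC/C(C)=C/CC=C(O[Si](C)(C)C)O[C@H]1C[C@H]2C(C)(C)CCC[C@]2(C)C=C1C | intermediate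
19 | trimethylsilyl (4E,8E)-5,9,13-trimethyl-2-[(1S,4aS,8aS)-2,5,5,8a-tetramethyl-1,4,4a,5,6,7,8,8a-octahydronaphthalen-1-yl]tetradeca-4,8,12-trienoate | CC(C)=CCC/C(C)=C/CC/C(C)=C/CC(C(=O)O[Si](C)(C)C)[C@H]1C(C)=CC[C@H]2C(C)(C)CCC[C@]12C | intermediate
20 | (4E,8E)-5,9,13-trimethyl-2-[(1S,4aS,8aS)-2,5,5,8a-tetramethyl-1,4,4a,5,6,7,8,8a-octahydronaphthalen-1-yl]tetradeca-4,8,12-trienoic acid (both configurations at C2 of the acid) | CC(C)=CCC/C(C)=C/CC/C(C)=C/CC(C(=O)O)[C@H]1C(C)=CC[C@H]2C(C)(C)CCC[C@]12C | intermediate
21 | 2-thioxopyridin-1(2H)-yl ester of acid 20 | CC(C)=CCC/C(C)=C/CC/C(C)=C/CC(C(=O)ON3C=CC=CC3=S)[C@H]1C(C)=CC[C@H]2C(C)(C)CCC[C@]12C | intermediate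
22 | (4aS,5S,8aS)-1,1,4a,6-tetramethyl-5-[(3E,7E)-4,8,12-trimethyltrideca-3,7,11-trien-1-yl]-1,2,3,4,4a,5,8,8a-octahydronaphthalene | CC(C)=CCC/C(C)=C/CC/C(C)=C/CC[C@H]1C(C)=CC[C@H]2C(C)(C)CCC[C@]12C | target

**Step count**

Total step count: 12. Longest linear sequence: 11 steps (steps 1–8 and 10–12); step 9 is the one-step side branch to acid 16.

**Steps most likely to fail**

Step 4. Electron transfer to the unhindered aldehyde may outrun that to the doubly neopentyl ketone, so that aldehyde ketyls pair between molecules or are reduced to the alcohol before the C5–C6 bond forms. The fallback sets out from 5 and comes back at 6. The aldehyde alone is reduced (NaBH4, MeOH, −40 °C) to (2R)-2-(4-hydroxy-2-methylbutyl)-2,6,6-trimethylcyclohexan-1-one F1, which is converted (I2, PPh3, imidazole, CH2Cl2) into (2R)-2-(4-iodo-2-methylbutyl)-2,6,6-trimethylcyclohexan-1-one F2. SmI2 with HMPA in THF then closes ring B by an intramolecular Barbier reaction of the C6 iodide onto the C5 ketone, giving the ring-fusion alcohol (8aR)-4,4,7,8a-tetramethyloctahydronaphthalen-4a(2H)-ol F3. Syn-dehydration with methyl N-(triethylammoniosulfonyl)carbamate inner salt (benzene, 50 °C) should give 6, the only alkene F3 can form because C4 and C10 bear no hydrogen.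

Step 11. The ketene acetal carbon has to bond to C9 on the face that also carries the axial C10 methyl; if the shift is slow, fragmentation of the ketene acetal or elimination of the allylic oxygen to a diene may take over. The fallback sets out from 12 and comes back at 20. A Johnson–Claisen rearrangement (triethyl orthoacetate, cat. propanoic acid, 140 °C) uses the smallest possible ketene acetal and should give ethyl 2-[(1S,4aS,8aS)-2,5,5,8a-tetramethyl-1,4,4a,5,6,7,8,8a-octahydronaphthalen-1-yl]acetate F4. Its lithium enolate (LiN(i-Pr)2, THF, −78 °C) is alkylated at C11 with 13 to give ethyl (4E,8E)-5,9,13-trimethyl-2-[(1S,4aS,8aS)-2,5,5,8a-tetramethyl-1,4,4a,5,6,7,8,8a-octahydronaphthalen-1-yl]tetradeca-4,8,12-trienoate F5, and saponification (KOH, EtOH/H2O, reflux) gives 20.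

Step 7. Silylation may go toward C6 instead of C8, or the palladium enolate may lose a hydrogen of the C8 methyl instead of the ring hydrogen at C9 (exocyclic methylene ketone). The fallback sets out from 9 and comes back at 11. Selenenylation through the more substituted enol (PhSeCl, EtOAc, rt) should give (4aR,8aS)-3,4a,8,8-tetramethyl-3-(phenylselanyl)octahydronaphthalen-2(1H)-one F6, and oxidation (H2O2, pyridine, CH2Cl2, 0 °C to rt) gives the selenoxide, whose syn-elimination toward the C9 ring hydrogen leads to 11.

**Further compounds**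

F1 | step 4 | (2R)-2-(4-hydroxy-2-methylbutyl)-2,6,6-trimethylcyclohexan-1-one | OCCC(C)C[C@@]1(C)CCCC(C)(C)C1=O
F2 | step 4 | (2R)-2-(4-iodo-2-methylbutyl)-2,6,6-trimethylcyclohexan-1-one | ICCC(C)C[C@@]1(C)CCCC(C)(C)C1=O
F3 | step 4 | (8aR)-4,4,7,8a-tetramethyloctahydronaphthalen-4a(2H)-ol (both configurations at C4a and C7 of the name) | CC1CCC2(O)C(C)(C)CCC[C@]2(C)C1
F4 | step 11 | ethyl 2-[(1S,4aS,8aS)-2,5,5,8a-tetramethyl-1,4,4a,5,6,7,8,8a-octahydronaphthalen-1-yl]acetate | CCOC(=O)C[C@H]1C(C)=CC[C@H]2C(C)(C)CCC[C@]12C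
F5 | step 11 | ethyl (4E,8E)-5,9,13-trimethyl-2-[(1S,4aS,8aS)-2,5,5,8a-tetramethyl-1,4,4a,5,6,7,8,8a-octahydronaphthalen-1-yl]tetradeca-4,8,12-trienoate | CC(C)=CCC/C(C)=C/CC/C(C)=C/CC(C(=O)OCC)[C@H]1C(C)=CC[C@H]2C(C)(C)CCC[C@]12C
F6 | step 7 | (4aR,8aS)-3,4a,8,8-tetramethyl-3-(phenylselanyl)octahydronaphthalen-2(1H)-one | CC1([Se]c3ccccc3)C[C@@]2(C)CCCC(C)(C)[C@@H]2CC1=O
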